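The route rests on disconnecting the side chain between benzylic C1'' (on C6 of ring A) and vinylic C2''. The key step exploits the (E)-C2''=C3'' trisubstituted alkene carrying the C3'' methyl, next to the C6 benzylic carbon flanked by O5 and O7. Zirconium-catalysed syn-methylalumination of terminal alkyne 2 creates C3''–CH3, the E geometry and an alkenylalane, which palladium couples in the same flask with 6-(chloromethyl)chromone 7. The chloromethyl handle is placed at C6 by 5-OH-directed Mannich chemistry on 5,7-dihydroxychromone. The (2S) centre and ring B arrive afterwards by rhodium-catalysed asymmetric 1,4-arylation, and fluoride unmasks the phenols.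

Key step: step 6

Remark: compounds 1, 3 and 10 are taken as catalogue chemicals; the core carries flavanone numbering and the side-chain carbons are C1''–C8'' counted from ring A.

Step 1
Reactants: 1 methyl hex-5-ynoate
Product: 2 2-methylhept-6-yn-2-ol
Conditions: MeMgBr (3.3 equiv), THF, 0 °C → rt; aq NH4Cl
Reagents that add atoms: methylmagnesium bromide, C[Mg]Br
Why: Double Grignard addition to the ester (through the methyl ketone) should give the tertiary carbinol; the acetylenic C–H only consumes one further equivalent and is restored on work-up.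

Step 2
Reactants: 3 5,7-dihydroxy-4H-chromen-4-one
Product: 4 7-[(tert-butyldimethylsilyl)oxy]-5-hydroxy-4H-chromen-4-one
Conditions: TBSCl (1.1 equiv), imidazole (2.2 equiv), DMF, 0 °C → rt
Reagents that add atoms: tert-butyldimethylsilyl chloride, CC(C)(C)[Si](C)(C)Cl
Why: Chemoselective silyl ether formation at the acidic, unchelated 7-OH is expected, because the 5-OH is locked in a hydrogen bond to the C4 carbonyl.

Step 3
Reactants: 4 7-[(tert-butyldimethylsilyl)oxy]-5-hydroxy-4H-chromen-4-one
Product: 5 7-[(tert-butyldimethylsilyl)oxy]-6-[(dimethylamino)methyl]-5-hydroxy-4H-chromen-4-one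
Conditions: Me2N=CH2 I (Eschenmoser's salt, 1.05 equiv), i-Pr2NEt (1.1 equiv), CH2Cl2, 0 °C → rt; aq NaHCO3
Reagents that add atoms: N,N-dimethylmethyleneiminium iodide, C=[N+](C)C.[I-]
Why: Phenol Mannich aminomethylation should occur at C6, the only free position ortho to the only free hydroxyl (ortho delivery through the phenoxide, in line with the C6-selective halogenation of 5-hydroxy-7-alkoxychromones), and the preformed iminium salt avoids free secondary amine that would open the pyranone at C2.

Step 4
Reactants: 5 7-[(tert-butyldimethylsilyl)oxy]-6-[(dimethylamino)methyl]-5-hydroxy-4H-chromen-4-one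
Product: 6 5,7-bis[(tert-butyldimethylsilyl)oxy]-6-[(dimethylamino)methyl]-4H-chromen-4-one
Conditions: TBSOTf (1.3 equiv), 2,6-lutidine (2 equiv), CH2Cl2, 0 °C
Reagents that add atoms: tert-butyldimethylsilyl trifluoromethanesulfonate, CC(C)(C)[Si](C)(C)OS(=O)(=O)C(F)(F)F
Why: The silyl triflate is reactive enough to silylate the chelated, doubly flanked 5-OH, which removes the ortho-hydroxyl that would otherwise turn the later benzylic chloride into a quinone methide precursor.

Step 5
Reactants: 6 5,7-bis[(tert-butyldimethylsilyl)oxy]-6-[(dimethylamino)methyl]-4H-chromen-4-one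
Product: 7 5,7-bis[(tert-butyldimethylsilyl)oxy]-6-(chloromethyl)-4H-chromen-4-one
Conditions: ClCO2Et (1.5 equiv), CH2Cl2, 0 °C → rt; short silica plug, used directly
Reagents that add atoms: ethyl chloroformate, CCOC(=O)Cl
Why: Von Braun-type dealkylative chlorination: N-acylation gives an acylammonium ion whose electron-rich benzylic carbon is attacked by chloride, releasing the carbamate and leaving the silyl ethers untouched.

Step 6
Reactants: 2 2-methylhept-6-yn-2-ol; 7 5,7-bis[(tert-butyldimethylsilyl)oxy]-6-(chloromethyl)-4H-chromen-4-one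
Product: 9 5,7-bis[(tert-butyldimethylsilyl)oxy]-6-[(2E)-7-hydroxy-3,7-dimethyloct-2-en-1-yl]-4H-chromen-4-one, via alkenylalane 8 (not isolated)
Conditions: 2 (1.5 equiv), Me3Al (3 equiv per alkyne), Cp2ZrCl2 (0.25 equiv), CH2Cl2, 0 °C → rt; volatiles removed in vacuo; then 7 (1 equiv), Pd(PPh3)4 (5 mol %, zerovalent palladium), THF, rt; aq potassium sodium tartrate
Reagents that add atoms: trimethylaluminium, C[Al](C)C
Why: Negishi zirconium-catalysed carboalumination followed by alkenylalane–benzyl chloride cross-coupling: after O-alumination of the tertiary hydroxyl, Cp2ZrCl2/Me3Al adds CH3–Al syn across the terminal alkyne with methyl on the internal carbon (future C3'') and aluminium on the terminal carbon (future C2''), giving E-alkenylalane 8. Zerovalent palladium then inserts into the benzylic C–Cl bond of 7, the alkenyl group passes from aluminium to palladium with retention, and reductive elimination forms the C1''–C2'' bond. The closest known reaction type is the palladium-catalysed coupling of 2-methylalk-1-enylalanes with benzylic halides used to attach isoprenoid chains to arenes. No ring is closed and no stereocentre is formed; the only stereo-element, the E geometry of C2''=C3'', follows from syn-carbometalation and retentive coupling. The step needs methyl delivery to the internal alkyne carbon (secured by the terminal alkyne and the zirconocene catalyst), alkenyl rather than methyl transfer to palladium (sp2 groups transmetalate faster), and selectivity for the C–Cl bond over the pyranone carbonyl, which as a non-enolisable vinylogous ester facing THF-complexed alanes should be inert at room temperature.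

Step 7
Reactants: 10 4-bromobenzene-1,2-diol
Product: 11 4-bromo-1,2-bis[(tert-butyldimethylsilyl)oxy]benzene
Conditions: TBSCl (2.3 equiv), imidazole (4.6 equiv), DMF, rt
Reagents that add atoms: tert-butyldimethylsilyl chloride, CC(C)(C)[Si](C)(C)Cl
Why: Standard bis-silylation of the catechol gives the same fluoride-labile protection as on ring A.

Step 8
Reactants: 11 4-bromo-1,2-bis[(tert-butyldimethylsilyl)oxy]benzene
Product: 13 {3,4-bis[(tert-butyldimethylsilyl)oxy]phenyl}boronic acid, via aryllithium 12 (not isolated)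
Conditions: n-BuLi (1.1 equiv), THF, −78 °C; B(Oi-Pr)3 (1.5 equiv), −78 °C → rt; aq NH4Cl
Reagents that add atoms: triisopropyl borate, CC(C)OB(OC(C)C)OC(C)C; water, O
Why: Bromine–lithium exchange and borate trapping, then hydrolysis, should give the boronic acid; the lithium sits meta/para to the silyloxy groups, so no O-to-C silyl migration is expected.

Step 9
Reactants: 9 5,7-bis[(tert-butyldimethylsilyl)oxy]-6-[(2E)-7-hydroxy-3,7-dimethyloct-2-en-1-yl]-4H-chromen-4-one; 13 {3,4-bis[(tert-butyldimethylsilyl)oxy]phenyl}boronic acid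
Product: 14 (2S)-5,7-bis[(tert-butyldimethylsilyl)oxy]-2-{3,4-bis[(tert-butyldimethylsilyl)oxy]phenyl}-6-[(2E)-7-hydroxy-3,7-dimethyloct-2-en-1-yl]-2,3-dihydro-4H-chromen-4-one
Conditions: [Rh(OH)((S)-MeO-F12-BIPHEP)]2 (1.5 mol %, monovalent rhodium; ligand = (S)-6,6'-dimethoxy-2,2'-bis[bis(3,4,5-trifluorophenyl)phosphino]biphenyl), 13 (2.5 equiv), CH2Cl2/H2O 10:1, 20 °C
Reagents that add atoms: none
Why: Hayashi–Miyaura rhodium-catalysed asymmetric 1,4-addition of the arylboronic acid to the chromone C2=C3 bond, with protonolysis of the oxa-π-allyl by water; the ligand sets C2, the (S)-bisphosphine being expected to give 2S by analogy with (S)-BINAP giving (S)-3-arylcyclohexanones (same CIP sequence at the new centre), and the electron-poor phosphine should make the addition fast enough at 20 °C to outrun ring opening and 1,2-addition.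

Step 10
Reactants: 14 (2S)-5,7-bis[(tert-butyldimethylsilyl)oxy]-2-{3,4-bis[(tert-butyldimethylsilyl)oxy]phenyl}-6-[(2E)-7-hydroxy-3,7-dimethyloct-2-en-1-yl]-2,3-dihydro-4H-chromen-4-one
Product: 15 Prokinawan, (2S)-2-(3,4-dihydroxyphenyl)-5,7-dihydroxy-6-[(2E)-7-hydroxy-3,7-dimethyloct-2-en-1-yl]-2,3-dihydro-4H-chromen-4-one
Conditions: TBAF (5 equiv), AcOH (5 equiv), THF, 0 °C → rt
Reagents that add atoms: none
Why: Fluoride cleaves the four aryl silyl ethers, while the acetic acid buffer keeps the phenols protonated so that base-induced retro-oxa-Michael opening (racemisation at C2) is avoided; the alkene and tertiary alcohol see no acid.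

Compound list
1 | methyl hex-5-ynoate | C#CCCCC(=O)OC | starting material
2 | 2-methylhept-6-yn-2-ol | C#CCCCC(C)(C)O | intermediate
3 | 5,7-dihydroxy-4H-chromen-4-one | O=c1ccoc2cc(O)cc(O)c12 | starting material
4 | 7-[(tert-butyldimethylsilyl)oxy]-5-hydroxy-4H-chromen-4-one | O=c1ccoc2cc(O[Si](C)(C)C(C)(C)C)cc(O)c12 | intermediate
5 | 7-[(tert-butyldimethylsilyl)oxy]-6-[(dimethylamino)methyl]-5-hydroxy-4H-chromen-4-one | CN(C)Cc1c(O)c2c(cc1O[Si](C)(C)C(C)(C)C)occc2=O | intermediate
6 | 5,7-bis[(tert-butyldimethylsilyl)oxy]-6-[(dimethylamino)methyl]-4H-chromen-4-one | CN(C)Cc1c(O[Si](C)(C)C(C)(C)C)c2c(cc1O[Si](C)(C)C(C)(C)C)occc2=O | intermediate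
7 | 5,7-bis[(tert-butyldimethylsilyl)oxy]-6-(chloromethyl)-4H-chromen-4-one | ClCc1c(O[Si](C)(C)C(C)(C)C)c2c(cc1O[Si](C)(C)C(C)(C)C)occc2=O | intermediate
8 | alkenylalane: dimethyl{(1E)-6-[(dimethylalumanyl)oxy]-2,6-dimethylhept-1-en-1-yl}alumane (methyl and aluminium cis) | C/C(=C\[Al](C)C)CCCC(C)(C)O[Al](C)C | intermediate
9 | 5,7-bis[(tert-butyldimethylsilyl)oxy]-6-[(2E)-7-hydroxy-3,7-dimethyloct-2-en-1-yl]-4H-chromen-4-one | C/C(=C\Cc1c(O[Si](C)(C)C(C)(C)C)c2c(cc1O[Si](C)(C)C(C)(C)C)occc2=O)CCCC(C)(C)O | intermediate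
10 | 4-bromobenzene-1,2-diol | Oc1ccc(Br)cc1O | starting material
11 | 4-bromo-1,2-bis[(tert-butyldimethylsilyl)oxy]benzene | CC(C)(C)[Si](C)(C)Oc1ccc(Br)cc1O[Si](C)(C)C(C)(C)C | intermediate
12 | aryllithium: {3,4-bis[(tert-butyldimethylsilyl)oxy]phenyl}lithium | [Li]c1ccc(O[Si](C)(C)C(C)(C)C)c(O[Si](C)(C)C(C)(C)C)c1 | intermediate
13 | {3,4-bis[(tert-butyldimethylsilyl)oxy]phenyl}boronic acid | OB(O)c1ccc(O[Si](C)(C)C(C)(C)C)c(O[Si](C)(C)C(C)(C)C)c1 | intermediate
14 | (2S)-5,7-bis[(tert-butyldimethylsilyl)oxy]-2-{3,4-bis[(tert-butyldimethylsilyl)oxy]phenyl}-6-[(2E)-7-hydroxy-3,7-dimethyloct-2-en-1-yl]-2,3-dihydro-4H-chromen-4-one | C/C(=C\Cc1c(O[Si](C)(C)C(C)(C)C)cc2c(c1O[Si](C)(C)C(C)(C)C)C(=O)C[C@@H](c1ccc(O[Si](C)(C)C(C)(C)C)c(O[Si](C)(C)C(C)(C)C)c1)O2)CCCC(C)(C)O | intermediate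
15 | Prokinawan, (2S)-2-(3,4-dihydroxyphenyl)-5,7-dihydroxy-6-[(2E)-7-hydroxy-3,7-dimethyloct-2-en-1-yl]-2,3-dihydro-4H-chromen-4-one | C/C(=C\Cc1c(O)cc2c(c1O)C(=O)C[C@@H](c1ccc(O)c(O)c1)O2)CCCC(C)(C)O | target

Total step count: 10. Longest linear sequence: 7 steps (steps 2, 3, 4, 5, 6, 9, 10 from compound 3).

Steps most likely to fail

Step 3. The iminium ion may attack C8 (para to the 5-hydroxyl) or both positions, or the chelated phenol may react sluggishly, so that regiocontrol is lost. The fallback sets out from 4 and returns at 7. Iodination of 4 with N-iodosuccinimide in DMF at rt, a reaction type known to go ortho to the free 5-hydroxyl in 5-hydroxy-7-alkoxy-chromones and -flavones, should give 7-[(tert-butyldimethylsilyl)oxy]-5-hydroxy-6-iodo-4H-chromen-4-one F1. Silylation with TBSOTf/2,6-lutidine would give 5,7-bis[(tert-butyldimethylsilyl)oxy]-6-iodo-4H-chromen-4-one F2. Stille hydroxymethylation with Bu3SnCH2OH and Pd(PPh3)4 (zerovalent palladium) in dioxane at 90 °C would give 5,7-bis[(tert-butyldimethylsilyl)oxy]-6-(hydroxymethyl)-4H-chromen-4-one F3. MsCl, Et3N and LiCl in CH2Cl2/THF at 0 °C would then convert F3 into chloride 7.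

Step 6. Possible failures are competing methyl transfer from aluminium, slow oxidative addition at the benzylic chloride flanked by two silyloxy groups, Lewis-acid-induced loss of the 5-O-silyl group followed by quinone-methide decomposition, and addition of aluminium species to the pyranone. The fallback sets out from 2 and 7 and returns at 9, forming the same bond with reversed polarity. Carboalumination of 2 as in step 6 followed by an iodine quench (THF, −30 °C) should give (6E)-7-iodo-2,6-dimethylhept-6-en-2-ol F4. LiCl-mediated insertion of zinc dust into 7 (THF, rt) should give the benzylic zinc chloride {[5,7-bis(tert-butyldimethylsilyloxy)-4-oxo-4H-chromen-6-yl]methyl}zinc chloride F5, a reagent class that tolerates carbonyl groups. Negishi coupling of F5 with F4 (Pd(OAc)2, divalent palladium, with SPhos, THF, rt; conditions known to tolerate free hydroxyl groups) would give 9.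

Step 9. Insertion into the electron-rich, heavily substituted chromone may be slow, allowing ring opening of the rhodium enolate to a chalcone and protodeboronation of the electron-rich boronic acid; facial selectivity may be insufficient or of the opposite sense. The fallback sets out from 9 and 13 and returns at 14, replacing asymmetric catalysis by kinetic resolution. Addition with the achiral catalyst [Rh(OH)(cod)]2 (monovalent rhodium) in dioxane/H2O at 40 °C should give the racemic flavanone rac-5,7-bis[(tert-butyldimethylsilyl)oxy]-2-{3,4-bis[(tert-butyldimethylsilyl)oxy]phenyl}-6-[(2E)-7-hydroxy-3,7-dimethyloct-2-en-1-yl]-2,3-dihydro-4H-chromen-4-one F6. Noyori transfer hydrogenation with RuCl(p-cymene)[(R,R)-TsDPEN] (divalent ruthenium) and HCO2H/Et3N at rt, run to just over half conversion, is expected to reduce the (2R)-enantiomer to the cis-alcohol (2R,4R)-5,7-bis[(tert-butyldimethylsilyl)oxy]-2-{3,4-bis[(tert-butyldimethylsilyl)oxy]phenyl}-6-[(2E)-7-hydroxy-3,7-dimethyloct-2-en-1-yl]-3,4-dihydro-2H-chromen-4-ol F7. Chromatography would then remove F7 and leave (2S)-flavanone 14.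

Further compounds
F1 | step 3 | 7-[(tert-butyldimethylsilyl)oxy]-5-hydroxy-6-iodo-4H-chromen-4-one | O=c1ccoc2cc(O[Si](C)(C)C(C)(C)C)c(I)c(O)c12
F2 | step 3 | 5,7-bis[(tert-butyldimethylsilyl)oxy]-6-iodo-4H-chromen-4-one | O=c1ccoc2cc(O[Si](C)(C)C(C)(C)C)c(I)c(O[Si](C)(C)C(C)(C)C)c12
F3 | step 3 | 5,7-bis[(tert-butyldimethylsilyl)oxy]-6-(hydroxymethyl)-4H-chromen-4-one | O=c1ccoc2cc(O[Si](C)(C)C(C)(C)C)c(CO)c(O[Si](C)(C)C(C)(C)C)c12
F4 | step 6 | (6E)-7-iodo-2,6-dimethylhept-6-en-2-ol | C/C(=C\I)CCCC(C)(C)O
F5 | step 6 | {[5,7-bis(tert-butyldimethylsilyloxy)-4-oxo-4H-chromen-6-yl]methyl}zinc chloride | Cl[Zn]Cc1c(O[Si](C)(C)C(C)(C)C)c2c(cc1O[Si](C)(C)C(C)(C)C)occc2=O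
F6 | step 9 | rac-5,7-bis[(tert-butyldimethylsilyl)oxy]-2-{3,4-bis[(tert-butyldimethylsilyl)oxy]phenyl}-6-[(2E)-7-hydroxy-3,7-dimethyloct-2-en-1-yl]-2,3-dihydro-4H-chromen-4-one | C/C(=C\Cc1c(O[Si](C)(C)C(C)(C)C)cc2c(c1O[Si](C)(C)C(C)(C)C)C(=O)CC(c1ccc(O[Si](C)(C)C(C)(C)C)c(O[Si](C)(C)C(C)(C)C)c1)O2)CCCC(C)(C)O
F7 | step 9 | (2R,4R)-5,7-bis[(tert-butyldimethylsilyl)oxy]-2-{3,4-bis[(tert-butyldimethylsilyl)oxy]phenyl}-6-[(2E)-7-hydroxy-3,7-dimethyloct-2-en-1-yl]-3,4-dihydro-2H-chromen-4-ol | C/C(=C\Cc1c(O[Si](C)(C)C(C)(C)C)cc2c(c1O[Si](C)(C)C(C)(C)C)[C@H](O)C[C@H](c1ccc(O[Si](C)(C)C(C)(C)C)c(O[Si](C)(C)C(C)(C)C)c1)O2)CCCC(C)(C)O
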